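## Structural features

The target is a 2,3-dihydrobenzofuran. Ring A (benzo ring, C3a to C7a) carries an allyl group on C5 and a methoxy group on C7. Ring B (O1, C2, C3, C3a, C7a) carries the 4-hydroxy-3-methoxyphenyl ring C on C2 and a CH2 group (C9) on C3, whose oxygen is the phenolic oxygen of a second 4-allyl-2-methoxyphenyl unit. The only stereocentres are C2 (S) and C3 (R); they are adjacent, and ring C and C9 sit trans across ring B. Fragile groups are the two terminal allyl groups (they move into conjugation with strong base or metal hydrides and react with electrophilic halogen and boranes), the free phenol, and the O1–C2 bond, which is benzylic and para to an oxygen donor and therefore ionises in acid. That ionisation is also an asset: C2 can settle to the trans isomer through its cation, whereas C3, a benzylic methine without a heteroatom, cannot be corrected once it is set. The real difficulty is therefore the absolute configuration at C3, together with joining three electron-rich arenes without touching the allyl groups. The key step uses the fact that C2 and C3 are neighbouring sp3 carbons that each bear exactly one aryl ring, with oxygen on C2 and the C9 oxygen one carbon beyond C3. This is the pattern left when ring C and ring A are added across the C2=C3 bond of a 3-oxygenated propenyl boron compound, with boron marking C2 for oxygenation.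

## Logic of the disconnections

19 to 18: the O–Si bond of the ring C phenol is cut last. Keeping this phenol silylated until the end means that at every earlier stage only one hydroxyl is free to react. The demand is a silyl group that survives an aryllithium, mild acid and a Mitsunobu reaction and leaves under conditions that spare two allyl groups.

18 to 17 and 9: the C9–O aryl ether bond is cut. This removes a whole eugenol unit in one stroke and keeps an allylic aryl ether and a second allyl arene out of the palladium step. The forward step must be a substitution at a beta-branched primary carbon that does not eliminate towards C3, and 17 must have C9–OH as its only free hydroxyl.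

17 to 15 (through 16): the O1–C2 bond is cut. C2 is benzylic and para-oxygenated, so the bond can form by capture of a C2 cation by the ring A phenol, and the trans ring is the thermodynamic outcome. This turns ring B into an open chain with a secondary alcohol at C2. The demand is that C3 already has the right configuration and is not eroded, that the phenol and C9 protecting groups fall in the same acid, and that the ring C silyl ether stays.

15 to 14: the C2–O bond is traced to a C2–B bond. Oxidation of a boronic ester is stereoretentive and mild, so boron can stand in for oxygen through the C–C bond formations. The oxidant must spare the allyl groups and the aryl silyl ether.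

14 to 2, 8 and 11 (through 12 and 13): the C2–aryl bond to ring C and the C3–C3a bond are cut together. This is the largest simplification: three fragments of similar size, two C–C bonds and both stereocentres in one step, with C3 set by the catalyst. The demand is a 1,2-metallate shift that beats direct transmetallation on a beta-substituted alkenyl boronate, and enantiofacial control by the ligand.

8 to 4 and 6 (through 7), 4 to 3, 6 to 5: the C–B bond comes from anti-Markovnikov syn hydroboration of a terminal alkyne, which fixes the (E) geometry, and the hindered diol on boron is made from a 1,2-diketone. The hydroboration must be regioselective next to a propargylic oxygen, and the diol exchange must be complete.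

11 to 10 to 9: the O–CH2 bond of the acetal and the C–Br bond are cut. Ring A with its allyl, methoxy and oxygen is eugenol itself, so only a bromine ortho to the phenol has to be added. The demand is ring bromination that leaves the allyl alkene alone.

2 to 1: the O–Si bond is cut, which leads back to a commercial bromophenol.

## Other disconnections considered

Alternative 1: The cut is C3–C3a, formed in the forward direction by migration. The (S)-flavanone A2 is treated with PhI(OAc)2 (trivalent iodine), acid and trimethyl orthoformate. Its enol ether is iodinated at the alpha-carbon (the future C3), the ring A carbon (future C3a) shifts from the carbonyl carbon to that carbon as iodine leaves, and the pyranone contracts to ring B with the former carbonyl carbon as the C9 methyl ester, giving A1.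
- In its favour: ring B, the C3–C3a bond and C9 at a useful oxidation level arrive in one operation from an easily assembled heterocycle. Only C2 needs a catalyst, and C3 follows because the ester alpha-centre can settle trans.
- Against it here: the hypervalent iodine reagent attacks terminal alkenes and electron-rich arenes, so ring A must carry bromine in place of allyl and ring C must be deactivated as a mesylate. That adds ester reduction, a cross-coupling to install the C5 allyl group, and mesylate cleavage. Flavanones also open reversibly to chalcones in acid, which endangers the C2 configuration of A2, the only source of chirality.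
- Comparison: on structure it is the equal of the chosen plan in trans control (both rely on thermodynamic preference) and better in needing no organolithium and no special boron ligand. On mechanism it is weaker, because chirality rests on a centre that can racemise under the conditions of its own key step, whereas the chosen plan sets the non-epimerisable C3 directly. On step economy it is longer by roughly two to three steps after the key step.

Alternative 2: The cuts are C3–C3a and the C9–O bond to a nitroxide. Photoexcited fac-Ir(ppy)3 (trivalent iridium) transfers one electron to the aryl iodide A4, iodide leaves, the C3a radical closes 5-exo onto the vinyl group to form C3–C3a and ring B, and TEMPO traps the primary C9 radical to give A3.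
- In its favour: neutral, mild conditions; ring closure and C9 oxygenation in one step; the C2 stereocentre of A4 could come from a catalytic asymmetric allylic etherification and is untouched by the radical step.
- Against it here: C3 is set under kinetic control by 1,2-induction from C2, which for 5-exo aryl radical closures of this type is usually modest and cannot be corrected afterwards. A4 is a doubly activated (allylic and benzylic) aryl ether prone to ionisation and sigmatropic rearrangement. The asymmetric etherification would need a phenoxide flanked by iodine and methoxy. The N–O bond must still be cleaved reductively before etherification at C9.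
- Comparison: on step economy this plan is the equal of the chosen one or slightly better (about seven to eight steps in total), and it is better in mildness. On structure and mechanism it is weaker where it matters: the chosen plan controls C3 by catalyst and lets C2 follow thermodynamically, while here the catalyst controls the correctable centre and the uncorrectable one is left to substrate bias.

Alternative 3: The cut is O1–C7a. The secondary benzylic alkoxide of the bromo alcohol A6 displaces the ring A bromide under CuI, 1,10-phenanthroline and Cs2CO3 (monovalent copper), closing ring B to give A5 with C2 and C3 unchanged.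
- In its favour: both stereocentres are transferred with retention, so nothing depends on equilibration through a cation, and the oxygen placed on C2 becomes O1 itself. The (1S,2R) pattern of A6 is the one a conjunctive diarylation delivers, so this closure could be combined with the chosen key step.
- Against it here: the bromide is flanked by a methoxy group and the side chain and is hindered for copper. Hot carbonate with a benzylic C3–H beta to an aryloxy group invites loss of the eugenol unit by elimination and migration of the allyl groups. Ring A would need two differentiated halogens, which eugenol does not provide directly. The final acetal cleavage still needs acid.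
- Comparison: on stereochemical fidelity it is the better plan in principle, since C2 never ionises. On mechanism it is harsher and less certain for this hindered, base-sensitive substrate. On step economy it is equal or one step longer because of the ring A precursor.

Key step: step 7

Remarks on the chemistry (assumptions):
- The diol on boron is a spectator. The cyclic ester of cis-1,2-dimethyl-1,2-dihydroacenaphthylene-1,2-diol ("mac") is used instead of the pinacol ester, because ate complexes of beta-substituted alkenyl pinacol boronates tend to transmetallate directly; carbon skeletons and the bonds formed are unchanged.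
- Pd(OAc)2 is a divalent palladium precatalyst; the species that inserts into the C–Br bond is zerovalent palladium formed from it in the flask.
- O1 of the target is the phenolic oxygen of ring A; the oxygen put on C2 by oxidation of boron leaves as water in step 9.
- Which antipode of MandyPhos (a C2-symmetric 1,1'-bis(diarylphosphino)-2,2'-bis[alpha-(dimethylamino)benzyl]ferrocene) gives the (1S,2R) series is not assigned here; both are available and the one that does is meant.

## Route

Step 1
Reactants: 1 4-bromo-2-methoxyphenol
Product: 2 (4-bromo-2-methoxyphenoxy)triisopropylsilane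
Conditions: TIPSCl, imidazole, DMF, rt
Reagents that add atoms: triisopropylsilyl chloride, CC(C)[Si](Cl)(C(C)C)C(C)C
Why: Standard imidazole-mediated O-silylation of a phenol; the bulky aryl TIPS ether tolerates the later aryllithium, perborate and aqueous acid.

Step 2
Reactants: 3 propargyl alcohol
Product: 4 tert-butyldimethyl(prop-2-yn-1-yloxy)silane
Conditions: TBSCl, imidazole, CH2Cl2, 0 °C to rt
Reagents that add atoms: tert-butyldimethylsilyl chloride, CC(C)(C)[Si](C)(C)Cl
Why: Routine silylation of a primary alcohol; a silyl ether on the future C9 is a poor allylic leaving group and will not ionise under palladium.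

Step 3
Reactants: 5 acenaphthoquinone
Product: 6 cis-1,2-dimethyl-1,2-dihydroacenaphthylene-1,2-diol (meso)
Conditions: AlMe3 (3 equiv), toluene, 0 °C to rt; aq. Rochelle salt; recrystallise
Reagents that add atoms: trimethylaluminium, C[Al](C)C
Why: Double 1,2-addition of methyl to the diketone; the second methyl should add anti to the bulky aluminium alkoxide, which places the two hydroxyls cis, and crystallisation removes any trans diol.

Step 4
Reactants: 4 tert-butyldimethyl(prop-2-yn-1-yloxy)silane; 6 cis-1,2-dimethyl-1,2-dihydroacenaphthylene-1,2-diol
Product: 8 (E)-3-(tert-butyldimethylsilyloxy)prop-1-enylboronic acid mac ester (cyclic ester with 6), via alkenyl catechol boronate 7 (not isolated)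
Conditions: catecholborane, Cy2BH (5 mol%), THF, rt; then 6, rt
Reagents that add atoms: catecholborane, [H]B1Oc2ccccc2O1
Why: Dialkylborane-catalysed hydroboration of a terminal alkyne is syn and anti-Markovnikov and so gives the (E)-alkenyl boronate; catechol esters exchange readily with aliphatic 1,2-diols, which installs the mac ligand.

Step 5
Reactants: 9 eugenol
Product: 10 4-allyl-2-bromo-6-methoxyphenol
Conditions: NBS, i-Pr2NH (10 mol%), CH2Cl2, 0 °C, dark
Reagents that add atoms: N-bromosuccinimide, O=C1CCC(=O)N1Br
Why: Amine-catalysed ortho-bromination of a phenol with NBS; the only open activated ring position is ortho to the hydroxyl, and without light or water the terminal alkene and the benzylic CH2 should stay untouched.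

Step 6
Reactants: 10 4-allyl-2-bromo-6-methoxyphenol
Product: 11 5-allyl-1-bromo-3-methoxy-2-(methoxymethoxy)benzene
Conditions: MOMCl, i-Pr2NEt, CH2Cl2, 0 °C to rt
Reagents that add atoms: chloromethyl methyl ether, COCCl
Why: O-alkylation of the hindered phenol by a small, reactive alpha-chloro ether; the acetal is inert to the ate complex and to palladium and falls in the acid of step 9.

Step 7
Reactants: 2 (4-bromo-2-methoxyphenoxy)triisopropylsilane; 8 (E)-3-(tert-butyldimethylsilyloxy)prop-1-enylboronic acid mac ester; 11 5-allyl-1-bromo-3-methoxy-2-(methoxymethoxy)benzene
Product: 14 (1S,2R)-2-[5-allyl-3-methoxy-2-(methoxymethoxy)phenyl]-3-(tert-butyldimethylsilyloxy)-1-[3-methoxy-4-(triisopropylsilyloxy)phenyl]propylboronic acid mac ester, via aryllithium 12 (not isolated), via lithium boron ate complex 13 (not isolated)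
Conditions: t-BuLi (2.0 equiv), THF, −78 °C; then 8, −78 °C to rt; then 11, Pd(OAc)2 (3 mol%), MandyPhos (3.6 mol%), KOTf (2 equiv), THF, 60 °C
Reagents that add atoms: none
Why: Bromine–lithium exchange on 2 gives aryllithium 12, which adds to the vacant orbital on boron of 8 to give the four-coordinate ate complex 13. Pd(OAc)2 (divalent palladium) is reduced in the flask to a zerovalent palladium–MandyPhos complex that inserts into the C–Br bond of 11, and KOTf removes bromide as KBr so that the arylpalladium is cationic and can bind the electron-rich alkene of 13. Coordination triggers a 1,2-metallate shift: ring C migrates from boron to C2 on the face opposite palladium while C3 becomes bound to palladium, and C–C reductive elimination with retention then joins C3 to C3a and returns zerovalent palladium. The closest known reaction type is the palladium-catalysed enantioselective conjunctive cross-coupling of beta-substituted alkenyl boron ate complexes with aryl electrophiles, for which the hindered mac diol is the boron ligand of choice. No ring is closed. C3 is set by the chiral bisphosphine, which decides the alkene face that palladium binds; C2 is set relative to C3 by the anti relationship of migrating group and palladium together with the (E) geometry of 8, which gives the (1S,2R) diastereomer. The step needs the metallate shift to outrun direct transfer of the alkenyl or aryl group from boron to palladium (secured by the mac ligand and by keeping halide off palladium), reductive elimination to outrun beta-hydride or beta-silyloxy elimination from the C3–palladium intermediate (secured by the chelating bisphosphine), and the anionic alkene of 13 to outcompete the neutral allyl group of 11 for the cationic palladium.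

Step 8
Reactants: 14 (1S,2R)-propylboronic acid mac ester from step 7
Product: 15 (1S,2R)-2-[5-allyl-3-methoxy-2-(methoxymethoxy)phenyl]-3-(tert-butyldimethylsilyloxy)-1-[3-methoxy-4-(triisopropylsilyloxy)phenyl]propan-1-ol
Conditions: NaBO3·4H2O, THF/H2O, rt
Reagents that add atoms: sodium perborate, [Na+].[O-]OB=O
Why: Oxidation of a boronic ester by peroxide: C2 migrates from boron to oxygen with retention, so the (1S,2R) configuration carries over; perborate is mild enough for the aryl silyl ether and does not touch isolated alkenes.

Step 9
Reactants: 15 (1S,2R)-propan-1-ol from step 8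
Product: 17 [(2S,3R)-5-allyl-7-methoxy-2-[3-methoxy-4-(triisopropylsilyloxy)phenyl]-2,3-dihydrobenzofuran-3-yl]methanol, via phenol diol 16 (not isolated)
Conditions: 3 M aq. HCl, THF, 45 °C
Reagents that add atoms: none
Why: Aqueous acid hydrolyses the methoxymethyl acetal and the primary TBS ether to give 16; loss of water from C2 then gives a benzylic cation stabilised by the para silyloxy group, and the ring A phenol captures it to close ring B (intramolecular SN1 etherification). C2 is set under thermodynamic control relative to the fixed C3 (ring C and C9 trans), so the configuration C2 had in 15 does not matter; the aryl TIPS ether is expected to survive this acid.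

Step 10
Reactants: 17 dihydrobenzofuran alcohol from step 9; 9 eugenol
Product: 18 (2S,3R)-5-allyl-3-[(4-allyl-2-methoxyphenoxy)methyl]-7-methoxy-2-[3-methoxy-4-(triisopropylsilyloxy)phenyl]-2,3-dihydrobenzofuran
Conditions: PPh3, DIAD, THF, 0 °C to rt
Reagents that add atoms: none
Why: Mitsunobu etherification: the primary C9 alcohol is activated as its alkoxyphosphonium salt and displaced by the phenoxide of 9 in an SN2 step; no stereocentre is involved, and 17 has no other free hydroxyl.

Step 11
Reactants: 18 TIPS ether from step 10
Product: 19 4-[(2S,3R)-5-allyl-3-[(4-allyl-2-methoxyphenoxy)methyl]-7-methoxy-2,3-dihydrobenzofuran-2-yl]-2-methoxyphenol (target)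
Conditions: TBAF, AcOH, THF, 0 °C
Reagents that add atoms: none
Why: Fluoride cleaves the aryl Si–O bond; buffering with acetic acid keeps the phenoxide from opening ring B or moving the allyl groups.

## Compound list

1 | 4-bromo-2-methoxyphenol | COc1cc(Br)ccc1O | starting material
2 | (4-bromo-2-methoxyphenoxy)triisopropylsilane | COc1cc(Br)ccc1O[Si](C(C)C)(C(C)C)C(C)C | intermediate
3 | propargyl alcohol | C#CCO | starting material
4 | tert-butyldimethyl(prop-2-yn-1-yloxy)silane | C#CCO[Si](C)(C)C(C)(C)C | intermediate
5 | acenaphthoquinone | O=C1C(=O)c2cccc3cccc1c23 | starting material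
6 | cis-1,2-dimethyl-1,2-dihydroacenaphthylene-1,2-diol (meso) | C[C@]1(O)c2cccc3cccc(c32)[C@@]1(C)O | intermediate
7 | (E)-2-[3-(tert-butyldimethylsilyloxy)prop-1-enyl]-1,3,2-benzodioxaborole | CC(C)(C)[Si](C)(C)OC/C=C/B1Oc2ccccc2O1 | intermediate (not isolated)
8 | (E)-3-(tert-butyldimethylsilyloxy)prop-1-enylboronic acid mac ester | CC(C)(C)[Si](C)(C)OC/C=C/B1O[C@]2(C)c3cccc4cccc(c43)[C@]2(C)O1 | intermediate
9 | eugenol | C=CCc1ccc(O)c(OC)c1 | starting material
10 | 4-allyl-2-bromo-6-methoxyphenol | C=CCc1cc(Br)c(O)c(OC)c1 | intermediate
11 | 5-allyl-1-bromo-3-methoxy-2-(methoxymethoxy)benzene | C=CCc1cc(Br)c(OCOC)c(OC)c1 | intermediate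
12 | [3-methoxy-4-(triisopropylsilyloxy)phenyl]lithium | [Li]c1ccc(O[Si](C(C)C)(C(C)C)C(C)C)c(OC)c1 | intermediate (not isolated)
13 | lithium (E)-alkenyl(aryl)borate of the mac diol (ate complex of 8 and 12) | [Li+].CC(C)(C)[Si](C)(C)OC/C=C/[B-]1(c2ccc(O[Si](C(C)C)(C(C)C)C(C)C)c(OC)c2)O[C@]2(C)c3cccc4cccc(c43)[C@]2(C)O1 | intermediate (not isolated)
14 | (1S,2R)-2-[5-allyl-3-methoxy-2-(methoxymethoxy)phenyl]-3-(tert-butyldimethylsilyloxy)-1-[3-methoxy-4-(triisopropylsilyloxy)phenyl]propylboronic acid mac ester | CC(C)(C)[Si](C)(C)OC[C@H]([C@H](B1O[C@]2(C)c3cccc4cccc(c43)[C@]2(C)O1)c1ccc(O[Si](C(C)C)(C(C)C)C(C)C)c(OC)c1)c1cc(CC=C)cc(OC)c1OCOC | intermediate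
15 | (1S,2R)-2-[5-allyl-3-methoxy-2-(methoxymethoxy)phenyl]-3-(tert-butyldimethylsilyloxy)-1-[3-methoxy-4-(triisopropylsilyloxy)phenyl]propan-1-ol | CC(C)(C)[Si](C)(C)OC[C@H]([C@H](O)c1ccc(O[Si](C(C)C)(C(C)C)C(C)C)c(OC)c1)c1cc(CC=C)cc(OC)c1OCOC | intermediate
16 | (1S,2R)-2-(5-allyl-2-hydroxy-3-methoxyphenyl)-1-[3-methoxy-4-(triisopropylsilyloxy)phenyl]propane-1,3-diol | OC[C@H]([C@H](O)c1ccc(O[Si](C(C)C)(C(C)C)C(C)C)c(OC)c1)c1cc(CC=C)cc(OC)c1O | intermediate (not isolated)
17 | [(2S,3R)-5-allyl-7-methoxy-2-[3-methoxy-4-(triisopropylsilyloxy)phenyl]-2,3-dihydrobenzofuran-3-yl]methanol | OC[C@H]1c2cc(CC=C)cc(OC)c2O[C@@H]1c1ccc(O[Si](C(C)C)(C(C)C)C(C)C)c(OC)c1 | intermediate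
18 | (2S,3R)-5-allyl-3-[(4-allyl-2-methoxyphenoxy)methyl]-7-methoxy-2-[3-methoxy-4-(triisopropylsilyloxy)phenyl]-2,3-dihydrobenzofuran | C=CCc1ccc(OC[C@H]2c3cc(CC=C)cc(OC)c3O[C@@H]2c2ccc(O[Si](C(C)C)(C(C)C)C(C)C)c(OC)c2)c(OC)c1 | intermediate
19 | 4-[(2S,3R)-5-allyl-3-[(4-allyl-2-methoxyphenoxy)methyl]-7-methoxy-2,3-dihydrobenzofuran-2-yl]-2-methoxyphenol | C=CCc1ccc(OC[C@H]2c3cc(CC=C)cc(OC)c3O[C@@H]2c2ccc(O)c(OC)c2)c(OC)c1 | target

## Step count and least certain steps

Total: 11 steps. Longest linear sequence: 7 steps (steps 2, 4, 7, 8, 9, 10, 11, from 3 to 19).

Step 7 (key step). Most likely to go wrong: diversion of the ate complex into direct transmetallation, so that two-component coupling replaces the three-component process. The allylic silyloxy substituent on the alkene and the ortho-substituted, electron-rich bromide both slow the metallate shift, and residual halide blocks the vacant site on palladium. Second in likelihood is weak enantiofacial selection at C3 for this particular beta-substituent. Fallback (sets out from 11 and 2, returns at 17), using an auxiliary-controlled aldol in place of the catalytic diarylation: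
- Negishi coupling of 11 with BrZnCH2CO2Et (Pd2(dba)3, XPhos, THF) should give ethyl 2-[5-allyl-3-methoxy-2-(methoxymethoxy)phenyl]acetate F1.
- LiOH gives the arylacetic acid F2.
- The pivaloyl mixed anhydride of F2 acylates lithiated (S)-4-benzyloxazolidin-2-one to give the imide F3.
- Quenching 12 with DMF gives 3-methoxy-4-(triisopropylsilyloxy)benzaldehyde F4.
- Evans syn aldol reaction of F3 with F4 (Bu2BOTf, i-Pr2NEt, CH2Cl2, −78 °C) should give the (2S,3S) aldol adduct F5. Its two new centres have the same spatial arrangement as in 15.
- LiBH4 removes the auxiliary and gives the (1S,2R)-1,3-diol F6, which is 15 without its TBS group.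
- The acid of step 9 converts F6 through 16 into 17.

Step 9. Most likely to go wrong: a mismatch in the rates of the three events run in one pot. If C2 ionises before the phenol is free, or the cation lingers, it can be lost by elimination towards C3 (which would erase the C3 configuration) or be captured by formaldehyde-derived species, and the acid strength needed for the acetal slowly erodes the aryl TIPS ether. Fallback (sets out from 14, returns at 17): the unmasking is moved ahead of the oxidation. HCl in MeOH at rt removes the methoxymethyl and TBS groups from 14 while C2 still carries boron and cannot ionise, giving the phenol–alcohol boronate F7. NaBO3 then gives 16, which is isolated and closed in a separate operation free of nucleophilic solvent (catalytic TsOH, CH2Cl2, molecular sieves, 0 °C) to give 17.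

Step 10. Most likely to go wrong: elimination of the activated C9 oxygen across C3–C9, since the C3 hydrogen is benzylic, or sluggish displacement at the beta-branched carbon. Fallback (sets out from 17, returns at 18): a Williamson etherification in two operations. MsCl and Et3N give the C9 methanesulfonate F8, and preformed sodium eugenolate (9 with NaH) in DMF at 40 °C displaces it to give 18. A mesylate is preferred to a triflate so that the neighbouring ring A does not assist ionisation.

Step 5. Most likely to go wrong: competing addition of electrophilic bromine to the allyl alkene, or radical bromination of the doubly activated CH2. Fallback (sets out from 9, returns at 10): the alkene is deliberately masked. Br2 (2 equiv, CH2Cl2, 0 °C) brominates ring and alkene to give racemic 2-bromo-4-(2,3-dibromopropyl)-6-methoxyphenol F9, and zinc dust in AcOH/EtOH removes the vicinal dibromide to regenerate the allyl group and give 10.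

Step 4. Most likely to go wrong: incomplete exchange of catechol for the hindered diol, or erosion of regioselectivity next to the propargylic oxygen. Fallback (sets out from 4, returns at 8): stoichiometric hydroboration with Cy2BH (THF, 0 °C) gives the (E)-alkenyldicyclohexylborane F10. Me3NO (2 equiv) oxidises only the two B–cyclohexyl bonds to give the dicyclohexyl alkenylboronate F11, and 6 displaces cyclohexanol to give 8.

## Further compounds

F1 | step 7 | ethyl 2-[5-allyl-3-methoxy-2-(methoxymethoxy)phenyl]acetate | CCOC(=O)Cc1cc(CC=C)cc(OC)c1OCOC
F2 | step 7 | 2-[5-allyl-3-methoxy-2-(methoxymethoxy)phenyl]acetic acid | OC(=O)Cc1cc(CC=C)cc(OC)c1OCOC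
F3 | step 7 | (S)-3-{2-[5-allyl-3-methoxy-2-(methoxymethoxy)phenyl]acetyl}-4-benzyloxazolidin-2-one | O=C(Cc1cc(CC=C)cc(OC)c1OCOC)N1[C@@H](Cc2ccccc2)COC1=O
F4 | step 7 | 3-methoxy-4-(triisopropylsilyloxy)benzaldehyde | COc1cc(C=O)ccc1O[Si](C(C)C)(C(C)C)C(C)C
F5 | step 7 | (S)-3-{(2S,3S)-2-[5-allyl-3-methoxy-2-(methoxymethoxy)phenyl]-3-hydroxy-3-[3-methoxy-4-(triisopropylsilyloxy)phenyl]propanoyl}-4-benzyloxazolidin-2-one | O=C([C@@H](c1cc(CC=C)cc(OC)c1OCOC)[C@H](O)c1ccc(O[Si](C(C)C)(C(C)C)C(C)C)c(OC)c1)N1[C@@H](Cc2ccccc2)COC1=O
F6 | step 7 | (1S,2R)-2-[5-allyl-3-methoxy-2-(methoxymethoxy)phenyl]-1-[3-methoxy-4-(triisopropylsilyloxy)phenyl]propane-1,3-diol | OC[C@H]([C@H](O)c1ccc(O[Si](C(C)C)(C(C)C)C(C)C)c(OC)c1)c1cc(CC=C)cc(OC)c1OCOC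
F7 | step 9 | (1S,2R)-2-(5-allyl-2-hydroxy-3-methoxyphenyl)-3-hydroxy-1-[3-methoxy-4-(triisopropylsilyloxy)phenyl]propylboronic acid mac ester | OC[C@H]([C@H](B1O[C@]2(C)c3cccc4cccc(c43)[C@]2(C)O1)c1ccc(O[Si](C(C)C)(C(C)C)C(C)C)c(OC)c1)c1cc(CC=C)cc(OC)c1O
F8 | step 10 | [(2S,3R)-5-allyl-7-methoxy-2-[3-methoxy-4-(triisopropylsilyloxy)phenyl]-2,3-dihydrobenzofuran-3-yl]methyl methanesulfonate | CS(=O)(=O)OC[C@H]1c2cc(CC=C)cc(OC)c2O[C@@H]1c1ccc(O[Si](C(C)C)(C(C)C)C(C)C)c(OC)c1
F9 | step 5 | 2-bromo-4-(2,3-dibromopropyl)-6-methoxyphenol (racemic) | COc1cc(CC(Br)CBr)cc(Br)c1O
F10 | step 4 | (E)-[3-(tert-butyldimethylsilyloxy)prop-1-enyl]dicyclohexylborane | CC(C)(C)[Si](C)(C)OC/C=C/B(C1CCCCC1)C1CCCCC1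
F11 | step 4 | dicyclohexyl (E)-[3-(tert-butyldimethylsilyloxy)prop-1-enyl]boronate | CC(C)(C)[Si](C)(C)OC/C=C/B(OC1CCCCC1)OC1CCCCC1
A1 | alternative 1 | methyl (2S,3S)-5-bromo-7-methoxy-2-(4-methanesulfonyloxy-3-methoxyphenyl)-2,3-dihydrobenzofuran-3-carboxylate (trans) | COC(=O)[C@H]2c3cc(Br)cc(OC)c3O[C@@H]2c2ccc(OS(C)(=O)=O)c(OC)c2
A2 | alternative 1 | (S)-6-bromo-8-methoxy-2-(4-methanesulfonyloxy-3-methoxyphenyl)chroman-4-one | O=C1C[C@@H](c2ccc(OS(C)(=O)=O)c(OC)c2)Oc2c(OC)cc(Br)cc21
A3 | alternative 2 | 1-{[(2S,3R)-5-allyl-2-[4-(tert-butyldimethylsilyloxy)-3-methoxyphenyl]-7-methoxy-2,3-dihydrobenzofuran-3-yl]methoxy}-2,2,6,6-tetramethylpiperidine (trans) | CC1(C)CCCC(C)(C)N1OC[C@H]2c3cc(CC=C)cc(OC)c3O[C@@H]2c2ccc(O[Si](C)(C)C(C)(C)C)c(OC)c2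
A4 | alternative 2 | (S)-{4-[1-(4-allyl-2-iodo-6-methoxyphenoxy)prop-2-enyl]-2-methoxyphenoxy}(tert-butyl)dimethylsilane | C=C[C@H](Oc1c(I)cc(CC=C)cc1OC)c1ccc(O[Si](C)(C)C(C)(C)C)c(OC)c1
A5 | alternative 3 | (2S,3R)-5-allyl-3-[(4-allyl-2-methoxyphenoxy)methyl]-7-methoxy-2-[3-methoxy-4-(methoxymethoxy)phenyl]-2,3-dihydrobenzofuran | C=CCc1ccc(OC[C@H]2c3cc(CC=C)cc(OC)c3O[C@@H]2c2ccc(OCOC)c(OC)c2)c(OC)c1
A6 | alternative 3 | (1S,2R)-2-(5-allyl-2-bromo-3-methoxyphenyl)-3-(4-allyl-2-methoxyphenoxy)-1-[3-methoxy-4-(methoxymethoxy)phenyl]propan-1-ol | C=CCc1ccc(OC[C@H]([C@H](O)c2ccc(OCOC)c(OC)c2)c2cc(CC=C)cc(OC)c2Br)c(OC)c1
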